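The benzo ring (ring A) of the benzofuran is sparsely dressed: oxygen on C7, the acrylate carbon on C5 in a 1,3-relationship, and C–H at C4 and C6. That pattern is exactly what a Danheiser benzannulation writes onto a furan, so ring A is disconnected to a 3-furylketene and a silyloxyethyne. In one flask the step forges C3a–C4, C4–C5, C6–C7 and C7–C7a and hands over the C7 phenol free and the C5 oxygen silylated, ready for triflation and a Heck coupling. Its precursor is a 2-aryl-4-(diazoacetyl)furan whose C3 carboxyl already carries the protected (R)-danshensu ester, leaving only the free furan alpha-carbon (future C7a) for ring closure.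

Key step: step 11

Remark: danshensu is taken as the free (R)-acid (liberated from its commercial sodium salt) and 3-phenylisoxazole as a purchasable starting material.
Abbreviations: Ar = 3,4-bis(methoxymethoxy)phenyl; Dan = (2R)-1-tert-butoxy-3-[3,4-bis(methoxymethoxy)phenyl]-1-oxopropan-2-yl (protected danshensu bound through its C2 oxygen); MOM = methoxymethyl.

Step 1
Reactants: 1 danshensu
Product: 2 tert-butyl (2R)-3-(3,4-dihydroxyphenyl)-2-hydroxypropanoate
Conditions: Cl3CC(=NH)OtBu (2 equiv), THF/cyclohexane, rt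
Reagents that add atoms: tert-butyl 2,2,2-trichloroacetimidate, CC(C)(C)OC(=N)C(Cl)(Cl)Cl
Why: Catalyst-free imidate esterification: only the carboxylic acid is acidic enough to protonate the trichloroacetimidate and be tert-butylated, while the phenols and the secondary alcohol would need a Lewis acid, so the ester should form chemoselectively with the stereocentre untouched.

Step 2
Reactants: 2 tert-butyl (2R)-3-(3,4-dihydroxyphenyl)-2-hydroxypropanoate
Product: 3 tert-butyl (2R)-3-[3,4-bis(methoxymethoxy)phenyl]-2-hydroxypropanoate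
Conditions: MOMCl (2.2 equiv), K2CO3, acetone, 0 °C → rt
Reagents that add atoms: chloromethyl methyl ether, COCCl
Why: Williamson-type O-alkylation: K2CO3 ionizes only the two phenols, whose phenoxides take up the chloromethyl ether much faster than the neutral secondary alcohol, which stays free for the later acylations.

Step 3
Reactants: 4 3,4-dihydroxybenzoic acid
Product: 6 3,4-bis(methoxymethoxy)benzoic acid, via methoxymethyl ester 5 (not isolated)
Conditions: MOMCl (3.5 equiv), iPr2NEt, THF, 0 °C → rt; then LiOH, MeOH/H2O, rt; 1 M HCl to pH 4, 0 °C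
Reagents that add atoms: chloromethyl methyl ether, COCCl; lithium hydroxide, [Li+].[OH-] (its oxygen ends in the carboxyl group)
Why: Exhaustive O-alkylation of the phenols and the carboxylate followed by saponification, which should cleave only the acyloxymethyl ester because aryl MOM acetals are inert to hydroxide.

Step 4
Reactants: 6 3,4-bis(methoxymethoxy)benzoic acid; 7 Meldrum's acid
Product: 8 5-[Ar(hydroxy)methylidene]-2,2-dimethyl-1,3-dioxane-4,6-dione
Conditions: EDC·HCl, DMAP, CH2Cl2, 0 °C → rt
Reagents that add atoms: none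
Why: Carbodiimide activation and DMAP-mediated C-acylation of Meldrum's acid, the standard entry to acyl Meldrum's acids, which rest as the enol and are carried on crude.

Step 5
Reactants: 8 5-[Ar(hydroxy)methylidene]-2,2-dimethyl-1,3-dioxane-4,6-dione; 3 tert-butyl (2R)-3-[3,4-bis(methoxymethoxy)phenyl]-2-hydroxypropanoate
Product: 10 Dan 3-Ar-3-oxopropanoate, via aroylketene 9 (not isolated)
Conditions: PhMe, 90 °C
Reagents that add atoms: none
Why: Thermal cycloreversion of the acyl Meldrum's acid expels acetone and CO2 and the aroylketene so formed is captured by the secondary alcohol (acylketene alcoholysis) under neutral conditions that cannot epimerize the alpha-carbon.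

Step 6
Reactants: 11 bromopyruvic acid
Product: 13 allyl 3-bromo-2-oxopropanoate, via bromopyruvoyl chloride 12 (not isolated)
Conditions: Cl2CHOMe, 50 °C; then allyl alcohol, CH2Cl2, 0 °C → rt
Reagents that add atoms: allyl alcohol, C=CCO (dichloromethyl methyl ether, COC(Cl)Cl, supplies only the chlorine of 12)
Why: Acid chloride formation with dichloromethyl methyl ether, the base-free method used for pyruvoyl chloride, followed by alcoholysis (acyl substitution) should give the allyl ester without exposing the bromoketone to base.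

Step 7
Reactants: 10 Dan 3-Ar-3-oxopropanoate; 13 allyl 3-bromo-2-oxopropanoate
Product: 16 4-allyl 3-Dan 2-Ar-furan-3,4-dicarboxylate, via hydroxydihydrofuran 14 (not isolated), via tertiary mesylate 15 (not isolated)
Conditions: Et3N, THF, 0 °C → rt; then MsCl, Et3N, 0 °C → rt
Reagents that add atoms: none
Why: Feist–Benary furan synthesis in its interrupted form: the enolate of 10 adds to the highly electrophilic ketone of 13, the enol oxygen displaces bromide to close 14 (its carbinol centre forms without control and is erased), and mesylation-elimination of the tertiary carbinol aromatizes the ring under base, putting the allyl ester on C4 and hydrogen on C5 without exposing MOM ethers or the tert-butyl ester to acid.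

Step 8
Reactants: 16 4-allyl 3-Dan 2-Ar-furan-3,4-dicarboxylate
Product: 17 5-Ar-4-(Dan-oxycarbonyl)furan-3-carboxylic acid
Conditions: Pd(PPh3)4 (cat.), morpholine, THF, rt; pH 4 work-up
Reagents that add atoms: none
Why: Tsuji–Trost deallylation: zerovalent palladium ionizes only the allyl ester to a pi-allyl complex that morpholine intercepts, so the danshensu and tert-butyl esters and all MOM ethers should survive.

Step 9
Reactants: 17 5-Ar-4-(Dan-oxycarbonyl)furan-3-carboxylic acid
Product: 19 Dan 2-Ar-4-(diazoacetyl)furan-3-carboxylate, via acid chloride 18 (not isolated)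
Conditions: Me2C=C(Cl)NMe2, CH2Cl2, 0 °C → rt; then Me3SiCHN2 (2.5 equiv), MeCN/THF, 0 °C → rt
Reagents that add atoms: (trimethylsilyl)diazomethane, C[Si](C)(C)C=[N+]=[N-] (1-chloro-N,N,2-trimethylprop-1-en-1-amine, CC(C)=C(Cl)N(C)C, supplies only the chlorine of 18)
Why: The alpha-chloroenamine makes the acid chloride without liberating HCl (safe for MOM and tert-butyl groups) and C-acylation of trimethylsilyldiazomethane with loss of Me3SiCl then gives the diazomethyl ketone, the first stage of an Arndt–Eistert sequence.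

Step 10
Reactants: 20 3-phenylisoxazole
Product: 23 (triisopropylsilyloxy)ethyne, via 5-lithio-3-phenylisoxazole 21 (not isolated), via lithium ethynolate 22 (not isolated)
Conditions: LiN(iPr)2, THF, −78 → −40 °C; then iPr3SiOTf, −78 → 0 °C
Reagents that add atoms: triisopropylsilyl trifluoromethanesulfonate, CC(C)[Si](OS(=O)(=O)C(F)(F)F)(C(C)C)C(C)C
Why: Base removes the C5 proton, the most acidic site of a 3-substituted isoxazole, and the 5-lithio species fragments by N–O and C3–C4 cleavage into benzonitrile and the parent ynolate (the classical isoxazole route to ynolates), which the bulky silyl triflate traps on oxygen (ynolate O-silylation).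

Step 11
Reactants: 19 Dan 2-Ar-4-(diazoacetyl)furan-3-carboxylate; 23 (triisopropylsilyloxy)ethyne
Product: 28 Dan 2-Ar-7-hydroxy-5-(triisopropylsilyloxy)benzofuran-3-carboxylate, via furylketene 24 (not isolated), via cyclobutenone 25 (not isolated), via dienylketene 26 (not isolated), via cyclohexadienone 27 (not isolated)
Conditions: 23 (3 equiv), hν (300 nm, Pyrex), ClCH2CH2Cl, 25 °C; then 80 °C
Reagents that add atoms: none
Why: Light expels N2 from 19 and the furyl group migrates to the carbene carbon (Wolff rearrangement, forging C3a–C4) to give ketene 24, which adds ynol ether 23 in a [2+2] cycloaddition (C4–C5 and C6–C7) to give cyclobutenone 25; on heating, 4-electron conrotatory opening gives dienylketene 26, whose 6-electron disrotatory electrocyclization onto the free furan alpha-carbon (C7–C7a) gives dienone 27, and enolization delivers phenol 28. The closest known reaction type is the Danheiser benzannulation in its photochemical Wolff form, established for aryl and heteroaryl diazomethyl ketones with siloxyalkynes. Ring A is the only ring closed, by the thermal 6π electrocyclization, and aromatization pulls the reversible steps forward. No stereocentre is created in 28 (the sp3 carbons of 25 and 27 are transient and erased) and the two danshensu centres see only neutral conditions. Regiochemistry of the cycloaddition is needed and follows from polarity, the nucleophilic CH terminus of 23 bonding to the ketene carbonyl carbon so that silyloxy lands on C5 and the free hydroxyl on C7. Site selectivity of the closure is needed as well and is secured by the C3 ester, which blocks the furan beta-position so that only the alpha-carbon that becomes C7a can accept the ketene.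

Step 12
Reactants: 28 Dan 2-Ar-7-hydroxy-5-(triisopropylsilyloxy)benzofuran-3-carboxylate
Product: 29 Dan 2-Ar-7-(methoxymethoxy)-5-(triisopropylsilyloxy)benzofuran-3-carboxylate
Conditions: MOMCl, iPr2NEt, CH2Cl2, 0 °C → rt
Reagents that add atoms: chloromethyl methyl ether, COCCl
Why: Base-mediated O-alkylation of the free C7 phenol (MOM ether formation), which masks it so that only the C5 oxygen is unveiled in the next step and which falls off with the other acetals at the end.

Step 13
Reactants: 29 Dan 2-Ar-7-(methoxymethoxy)-5-(triisopropylsilyloxy)benzofuran-3-carboxylate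
Product: 31 Dan 2-Ar-7-(methoxymethoxy)-5-(trifluoromethanesulfonyloxy)benzofuran-3-carboxylate, via ammonium phenoxide 30 (not isolated)
Conditions: Bu4NF (1.1 equiv), THF, 0 °C; then PhNTf2, 0 °C → rt
Reagents that add atoms: N-phenylbis(trifluoromethanesulfonimide), O=S(=O)(N(c1ccccc1)S(=O)(=O)C(F)(F)F)C(F)(F)F
Why: Fluoride-induced cleavage of the aryl silyl ether gives the ammonium phenoxide, which is sulfonylated in the same flask by the triflimide, a known one-flask exchange of an aryl silyl ether for a triflate that avoids handling the free phenol.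

Step 14
Reactants: 3 tert-butyl (2R)-3-[3,4-bis(methoxymethoxy)phenyl]-2-hydroxypropanoate
Product: 32 Dan acrylate
Conditions: CH2=CHCOCl, Et3N, CH2Cl2, −20 → 0 °C
Reagents that add atoms: acryloyl chloride, C=CC(=O)Cl
Why: Schotten–Baumann-type O-acylation of the secondary alcohol with the acid chloride, in which no bond to the stereocentre is broken.

Step 15
Reactants: 31 Dan 2-Ar-7-(methoxymethoxy)-5-(trifluoromethanesulfonyloxy)benzofuran-3-carboxylate; 32 Dan acrylate
Product: 33 Dan 2-Ar-5-[(E)-3-(Dan-oxy)-3-oxoprop-1-en-1-yl]-7-(methoxymethoxy)benzofuran-3-carboxylate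
Conditions: Pd(OAc)2 (cat.), dppp, Et3N, DMF, 80 °C
Reagents that add atoms: none
Why: Mizoroki–Heck reaction: zerovalent palladium formed from Pd(OAc)2 and dppp inserts into the unhindered C5–OTf bond, syn carbopalladation at the acrylate terminus and syn beta-hydride elimination should give the E-cinnamate, and the amine base is too weak to epimerize the acyloxy esters.

Step 16
Reactants: 33 Dan 2-Ar-5-[(E)-3-(Dan-oxy)-3-oxoprop-1-en-1-yl]-7-(methoxymethoxy)benzofuran-3-carboxylate
Product: 34 Schizotenuin A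
Conditions: CF3CO2H/CH2Cl2/H2O (10:10:1), 0 °C → rt
Reagents that add atoms: none
Why: Acidolysis (acetal hydrolysis and alkyl–oxygen cleavage of the tert-butyl esters) should remove all seven MOM groups and both tert-butyl esters while the aryl ester, the cinnamate, the E-alkene and both stereocentres, which see no base, stay intact.

Compound list
1 | danshensu, (2R)-3-(3,4-dihydroxyphenyl)-2-hydroxypropanoic acid | O[C@H](Cc1ccc(O)c(O)c1)C(=O)O | starting material
2 | tert-butyl (2R)-3-(3,4-dihydroxyphenyl)-2-hydroxypropanoate | O[C@H](Cc1ccc(O)c(O)c1)C(=O)OC(C)(C)C | intermediate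
3 | tert-butyl (2R)-3-[3,4-bis(methoxymethoxy)phenyl]-2-hydroxypropanoate (Dan–OH) | O[C@H](Cc1ccc(OCOC)c(OCOC)c1)C(=O)OC(C)(C)C | intermediate
4 | 3,4-dihydroxybenzoic acid | O=C(O)c1ccc(O)c(O)c1 | starting material
5 | methoxymethyl 3,4-bis(methoxymethoxy)benzoate | COCOC(=O)c1ccc(OCOC)c(OCOC)c1 | intermediate
6 | 3,4-bis(methoxymethoxy)benzoic acid | O=C(O)c1ccc(OCOC)c(OCOC)c1 | intermediate
7 | Meldrum's acid, 2,2-dimethyl-1,3-dioxane-4,6-dione | CC1(C)OC(=O)CC(=O)O1 | starting material
8 | 5-[Ar(hydroxy)methylidene]-2,2-dimethyl-1,3-dioxane-4,6-dione (aroyl Meldrum's acid, enol form) | CC1(C)OC(=O)C(=C(O)c2ccc(OCOC)c(OCOC)c2)C(=O)O1 | intermediate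
9 | 3-Ar-3-oxoprop-1-en-1-one (aroylketene) | O=C=CC(=O)c1ccc(OCOC)c(OCOC)c1 | intermediate
10 | Dan 3-Ar-3-oxopropanoate | O=C(CC(=O)c1ccc(OCOC)c(OCOC)c1)O[C@H](Cc1ccc(OCOC)c(OCOC)c1)C(=O)OC(C)(C)C | intermediate
11 | bromopyruvic acid, 3-bromo-2-oxopropanoic acid | O=C(O)C(=O)CBr | starting material
12 | 3-bromo-2-oxopropanoyl chloride | O=C(Cl)C(=O)CBr | intermediate
13 | allyl 3-bromo-2-oxopropanoate | C=CCOC(=O)C(=O)CBr | intermediate
14 | 4-allyl 3-Dan 2-Ar-4-hydroxy-4,5-dihydrofuran-3,4-dicarboxylate (both C4 epimers) | C=CCOC(=O)C1(O)COC(c2ccc(OCOC)c(OCOC)c2)=C1C(=O)O[C@H](Cc1ccc(OCOC)c(OCOC)c1)C(=O)OC(C)(C)C | intermediate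
15 | 4-allyl 3-Dan 2-Ar-4-(methanesulfonyloxy)-4,5-dihydrofuran-3,4-dicarboxylate (both C4 epimers) | C=CCOC(=O)C1(OS(C)(=O)=O)COC(c2ccc(OCOC)c(OCOC)c2)=C1C(=O)O[C@H](Cc1ccc(OCOC)c(OCOC)c1)C(=O)OC(C)(C)C | intermediate
16 | 4-allyl 3-Dan 2-Ar-furan-3,4-dicarboxylate | C=CCOC(=O)c1coc(-c2ccc(OCOC)c(OCOC)c2)c1C(=O)O[C@H](Cc1ccc(OCOC)c(OCOC)c1)C(=O)OC(C)(C)C | intermediate
17 | 5-Ar-4-(Dan-oxycarbonyl)furan-3-carboxylic acid | O=C(O)c1coc(-c2ccc(OCOC)c(OCOC)c2)c1C(=O)O[C@H](Cc1ccc(OCOC)c(OCOC)c1)C(=O)OC(C)(C)C | intermediate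
18 | Dan 2-Ar-4-(chlorocarbonyl)furan-3-carboxylate | O=C(Cl)c1coc(-c2ccc(OCOC)c(OCOC)c2)c1C(=O)O[C@H](Cc1ccc(OCOC)c(OCOC)c1)C(=O)OC(C)(C)C | intermediate
19 | Dan 2-Ar-4-(diazoacetyl)furan-3-carboxylate | [N-]=[N+]=CC(=O)c1coc(-c2ccc(OCOC)c(OCOC)c2)c1C(=O)O[C@H](Cc1ccc(OCOC)c(OCOC)c1)C(=O)OC(C)(C)C | intermediate
20 | 3-phenylisoxazole | c1ccc(-c2ccon2)cc1 | starting material
21 | 5-lithio-3-phenylisoxazole | [Li]c1cc(-c2ccccc2)no1 | intermediate
22 | lithium ethynolate | [Li+].[O-]C#C | intermediate
23 | (triisopropylsilyloxy)ethyne | C#CO[Si](C(C)C)(C(C)C)C(C)C | intermediate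
24 | Dan 2-Ar-4-(2-oxoethenyl)furan-3-carboxylate (furylketene) | O=C=Cc1coc(-c2ccc(OCOC)c(OCOC)c2)c1C(=O)O[C@H](Cc1ccc(OCOC)c(OCOC)c1)C(=O)OC(C)(C)C | intermediate
25 | Dan 2-Ar-4-[4-oxo-2-(triisopropylsilyloxy)cyclobut-2-en-1-yl]furan-3-carboxylate (both epimers at the ring CH) | O=C1C=C(O[Si](C(C)C)(C(C)C)C(C)C)C1c1coc(-c2ccc(OCOC)c(OCOC)c2)c1C(=O)O[C@H](Cc1ccc(OCOC)c(OCOC)c1)C(=O)OC(C)(C)C | intermediate
26 | Dan 2-Ar-4-[4-oxo-2-(triisopropylsilyloxy)buta-1,3-dien-1-yl]furan-3-carboxylate (dienylketene; the isomer with furyl cis to the ketene arm closes) | O=C=CC(O[Si](C(C)C)(C(C)C)C(C)C)=Cc1coc(-c2ccc(OCOC)c(OCOC)c2)c1C(=O)O[C@H](Cc1ccc(OCOC)c(OCOC)c1)C(=O)OC(C)(C)C | intermediate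
27 | Dan 2-Ar-7-oxo-5-(triisopropylsilyloxy)-7,7a-dihydrobenzofuran-3-carboxylate (both C7a epimers) | O=C1C=C(O[Si](C(C)C)(C(C)C)C(C)C)C=C2C(C(=O)O[C@H](Cc3ccc(OCOC)c(OCOC)c3)C(=O)OC(C)(C)C)=C(c3ccc(OCOC)c(OCOC)c3)OC12 | intermediate
28 | Dan 2-Ar-7-hydroxy-5-(triisopropylsilyloxy)benzofuran-3-carboxylate | O=C(O[C@H](Cc1ccc(OCOC)c(OCOC)c1)C(=O)OC(C)(C)C)c1c(-c2ccc(OCOC)c(OCOC)c2)oc2c(O)cc(O[Si](C(C)C)(C(C)C)C(C)C)cc12 | intermediate
29 | Dan 2-Ar-7-(methoxymethoxy)-5-(triisopropylsilyloxy)benzofuran-3-carboxylate | O=C(O[C@H](Cc1ccc(OCOC)c(OCOC)c1)C(=O)OC(C)(C)C)c1c(-c2ccc(OCOC)c(OCOC)c2)oc2c(OCOC)cc(O[Si](C(C)C)(C(C)C)C(C)C)cc12 | intermediate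
30 | tetrabutylammonium 2-Ar-3-(Dan-oxycarbonyl)-7-(methoxymethoxy)benzofuran-5-olate | O=C(O[C@H](Cc1ccc(OCOC)c(OCOC)c1)C(=O)OC(C)(C)C)c1c(-c2ccc(OCOC)c(OCOC)c2)oc2c(OCOC)cc([O-])cc12.CCCC[N+](CCCC)(CCCC)CCCC | intermediate
31 | Dan 2-Ar-7-(methoxymethoxy)-5-(trifluoromethanesulfonyloxy)benzofuran-3-carboxylate | O=C(O[C@H](Cc1ccc(OCOC)c(OCOC)c1)C(=O)OC(C)(C)C)c1c(-c2ccc(OCOC)c(OCOC)c2)oc2c(OCOC)cc(OS(=O)(=O)C(F)(F)F)cc12 | intermediate
32 | Dan acrylate, tert-butyl (2R)-2-(acryloyloxy)-3-[3,4-bis(methoxymethoxy)phenyl]propanoate | C=CC(=O)O[C@H](Cc1ccc(OCOC)c(OCOC)c1)C(=O)OC(C)(C)C | intermediate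
33 | Dan 2-Ar-5-[(E)-3-(Dan-oxy)-3-oxoprop-1-en-1-yl]-7-(methoxymethoxy)benzofuran-3-carboxylate | O=C(/C=C/c1cc(OCOC)c2oc(-c3ccc(OCOC)c(OCOC)c3)c(C(=O)O[C@H](Cc3ccc(OCOC)c(OCOC)c3)C(=O)OC(C)(C)C)c2c1)O[C@H](Cc1ccc(OCOC)c(OCOC)c1)C(=O)OC(C)(C)C | intermediate
34 | Schizotenuin A, (2R)-2-{[5-{(E)-3-[(1R)-1-carboxy-2-(3,4-dihydroxyphenyl)ethoxy]-3-oxoprop-1-en-1-yl}-2-(3,4-dihydroxyphenyl)-7-hydroxybenzofuran-3-carbonyl]oxy}-3-(3,4-dihydroxyphenyl)propanoic acid | O=C(/C=C/c1cc(O)c2oc(-c3ccc(O)c(O)c3)c(C(=O)O[C@H](Cc3ccc(O)c(O)c3)C(=O)O)c2c1)O[C@H](Cc1ccc(O)c(O)c1)C(=O)O | target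

Total step count: 16.
Longest linear sequence: 11 steps (1, 2, 5, 7, 8, 9, 11, 12, 13, 15, 16; the branch through steps 3 and 4 is equally long).

Steps most likely to fail

Step 11. The arylfuran chromophore may absorb the light so that nitrogen loss stalls. The ketene may be consumed by O-acylation of the phenol already formed or by dimerization before it meets the alkyne. The ynol ether may isomerize by 1,3-silyl shift during the thermal stage. The fallback keeps the same bonds but makes the ketene thermally and stepwise; it sets out from 19 and comes back at 28. Silver-catalysed Wolff rearrangement of 19 in wet THF (PhCO2Ag, Et3N, THF/H2O; Arndt–Eistert homologation) should give the homologous 2-[5-Ar-4-(Dan-oxycarbonyl)furan-3-yl]acetic acid F1. 1-Chloro-N,N,2-trimethylprop-1-en-1-amine in CH2Cl2 should convert it into 2-[5-Ar-4-(Dan-oxycarbonyl)furan-3-yl]acetyl chloride F2. Slow addition of Et3N to F2 in the presence of 23 generates ketene 24 by dehydrochlorination and traps it as cyclobutenone 25, a known ketene–siloxyalkyne cycloaddition. Heating 25 in toluene then leads through 26 and 27 to 28.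

Step 10. Lithiation of the isoxazole may be incomplete, the ynolate or residual amide may add to the benzonitrile released in the same flask, and silylation may occur on carbon. The fallback generates the same ynolate by oxidation of an acetylide. It draws on no numbered compound: it starts from acetylene gas in place of 20 and rejoins the route at 22. Acetylene with n-BuLi in THF at −78 °C gives lithium acetylide F3. Lithium tert-butyl peroxide (from t-BuOOH and LiN(SiMe3)2) oxidizes F3 to ynolate 22, a known oxidation of lithium acetylides. iPr3SiOTf then gives 23 as in the main route.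

Step 16. Cleavage of seven acetals may stop short, formaldehyde or the methoxymethyl cation may attack the liberated catechol rings, and the polyphenol may oxidize in air during isolation. The fallback separates the two deprotections and removes the C1 unit with a soft nucleophile; it sets out from 33 and comes back at 34. ZnBr2 and n-PrSH in CH2Cl2 at 0 °C (thiol-assisted Lewis-acid cleavage of MOM ethers) should give the heptaphenol bis(tert-butyl ester) F4, the methoxymethyl groups leaving as a thioacetal. CF3CO2H/CH2Cl2 at 0 °C → rt then cleaves the tert-butyl esters of F4 to give 34; any ester already lost in the first stage is harmless.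

Further compounds
F1 | step 11 | 2-[5-Ar-4-(Dan-oxycarbonyl)furan-3-yl]acetic acid | OC(=O)Cc1coc(-c2ccc(OCOC)c(OCOC)c2)c1C(=O)O[C@H](Cc1ccc(OCOC)c(OCOC)c1)C(=O)OC(C)(C)C
F2 | step 11 | 2-[5-Ar-4-(Dan-oxycarbonyl)furan-3-yl]acetyl chloride | O=C(Cl)Cc1coc(-c2ccc(OCOC)c(OCOC)c2)c1C(=O)O[C@H](Cc1ccc(OCOC)c(OCOC)c1)C(=O)OC(C)(C)C
F3 | step 10 | lithium acetylide | [Li+].[C-]#C
F4 | step 16 | heptaphenol bis(tert-butyl ester), the MOM-free di-tert-butyl ester of Schizotenuin A | O=C(/C=C/c1cc(O)c2oc(-c3ccc(O)c(O)c3)c(C(=O)O[C@H](Cc3ccc(O)c(O)c3)C(=O)OC(C)(C)C)c2c1)O[C@H](Cc1ccc(O)c(O)c1)C(=O)OC(C)(C)C
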